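**Strategy**

The plan rests on cutting the 1,2-dioxene ring of xestin A back to a saturated 1,2-dioxane with a hemiketal OH at C6. In that ring C6 is a latent ketone, its α-carbon C5 is joined to C4, and C3 holds the peroxide oxygen O2. This is the array expected when a radical centred next to a ketone adds to a terminal alkene and the new radical captures dioxygen. One aerobic Mn(OAc)3 annulation should therefore forge C4–C5, C3–O2 and O1–C6 and close the ring. Its precursor is a C20 (E,E)-dienyl β-keto sulfoxide whose (R)-p-tolylsulfinyl group activates C5, makes the C3 epimers separable and later departs to create C4=C5; the partner is methyl but-3-enoate.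

Key step: step 4

Remark: ring atoms are numbered O1, O2, C3 (bearing CH2CO2Me), C4, C5, C6 (ketal carbon); the target is (3R,6R), with OMe at C6 cis to the C3 side chain, and the 3R series is to be assigned by X-ray analysis of a crystalline sulfinyl dioxane using the (R)-sulfur as internal reference.

**Route**

Step 1
Reactants: 1 1-bromo-6-chlorohexane; 2 (2E,4E)-hexa-2,4-dienyl acetate (sorbyl acetate)
Product: 4 (2E,4E)-12-chlorododeca-2,4-diene, via 6-chlorohexylmagnesium bromide 3 (not isolated)
Conditions: Mg, THF, 25–35 °C; then added to 2, Li2CuCl4 (2 mol %), THF, −20 → 0 °C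
Reagents that add atoms: none
Why: Magnesium inserts into C–Br far faster than into C–Cl, and the Li2CuCl4-catalysed (Kochi-type) allylic substitution of a primary dienyl acetate by a primary Grignard reagent is known to occur at the acetate-bearing carbon with the (E,E)-diene preserved.

Step 2
Reactants: 4 (2E,4E)-12-chlorododeca-2,4-diene; 5 ethyl 7-bromoheptanoate
Product: 7 ethyl (15E,17E)-nonadeca-15,17-dienoate, via (8E,10E)-dodeca-8,10-dienylmagnesium chloride 6 (not isolated)
Conditions: Mg (I2-activated), THF, 60 °C; then added slowly to 5, Li2CuCl4 (3 mol %), NMP (4 equiv), THF, 0 → 20 °C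
Reagents that add atoms: none
Why: Copper-catalysed alkyl–alkyl cross-coupling of a Grignard reagent with a primary bromide (Kochi coupling in its NMP-promoted form) outruns Grignard addition to the ester, so the C19 chain should be completed without a carboxyl protecting group.

Step 3
Reactants: 7 ethyl (15E,17E)-nonadeca-15,17-dienoate; 8 (R)-methyl p-tolyl sulfoxide
Product: 10 (16E,18E)-1-[(R)-p-tolylsulfinyl]icosa-16,18-dien-2-one, via [(R)-p-tolylsulfinyl]methyllithium 9 (not isolated)
Conditions: 8 (2.2 equiv), LiN(i-Pr)2 (2.2 equiv), THF, −78 °C; then 7, −78 → 0 °C; aq NH4Cl; recrystallisation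
Reagents that add atoms: none
Why: Claisen-type acylation of the configurationally stable α-sulfinyl carbanion by the ester should give the β-keto sulfoxide with sulfur unchanged, the second equivalent of carbanion deprotonating the acidic product and thereby preventing over-addition.

Step 4
Reactants: 10 (16E,18E)-1-[(R)-p-tolylsulfinyl]icosa-16,18-dien-2-one; 11 methyl but-3-enoate; 12 dioxygen (air)
Product: 14 methyl 2-[(3R)-6-hydroxy-6-[(14E,16E)-octadeca-14,16-dienyl]-5-[(R)-p-tolylsulfinyl]-1,2-dioxan-3-yl]acetate (C5 and C6 unassigned), via ring-opened hydroperoxy keto sulfoxide 13 (not isolated)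
Conditions: Mn(OAc)3·2H2O (0.3 equiv), air (1 atm), AcOH/11 3:1 (11 in about 200-fold excess, recovered by distillation), 10 added over 6 h to 0.01 M, 23 °C; SiO2 (3R series separated from 3S series)
Reagents that add atoms: none
Why: Proposed new method: trivalent manganese oxidises the enol form of 10 to an electrophilic C5 radical that adds to the CH2 terminus of 11 (C4–C5), the secondary C3 radical is captured by triplet dioxygen (C3–O2), and the peroxyl radical is reduced by divalent manganese or by hydrogen transfer from 10 to hydroperoxide 13, which closes onto the C6 carbonyl (O1–C6). The closest known reaction type is the Mn(OAc)3/air annulation of 1,3-dicarbonyl compounds, β-keto sulfones and β-keto sulfoxides with aryl- or 1,1-disubstituted alkenes to 1,2-dioxan-3-ols; new here is a monosubstituted, unactivated alkene, a class known to accept such radicals in Mn(OAc)3 additions run without oxygen. The single ring closes by 6-exo-trig hemiketalisation, which is reversible. C3 is set without control in the oxygen capture, so both C3 epimers are expected, whereas C5 (enolisable through the ring-opened tautomer) and C6 (hemiketal) can equilibrate towards the chair with axial OH and equatorial carbon substituents; the fixed (R)-sulfur makes the 3R and 3S series diastereomers that chromatography should part. The step needs regioselectivity, given by radical attack at the unsubstituted alkene carbon, and chemoselectivity for 11 over the intrinsically more reactive tail diene, which the substrate does not secure by itself and which is enforced by using 11 as co-solvent at high dilution of 10.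

Step 5
Reactants: 14 methyl 2-[(3R)-6-hydroxy-6-[(14E,16E)-octadeca-14,16-dienyl]-5-[(R)-p-tolylsulfinyl]-1,2-dioxan-3-yl]acetate
Product: 15 methyl 2-[(3R,6R)-6-methoxy-6-[(14E,16E)-octadeca-14,16-dienyl]-5-[(R)-p-tolylsulfinyl]-1,2-dioxan-3-yl]acetate (C5 unassigned)
Conditions: MeOH, TsOH·H2O (10 mol %), 3 Å MS, 23 °C; NaHCO3 quench; SiO2 (minor C6 epimer and residual 3S material removed)
Reagents that add atoms: methanol, CO
Why: Acid-catalysed acetal exchange of the peroxy hemiketal is reversible, so the methoxy group should settle axial under the anomeric effect with the long chain and the C3 side chain equatorial, which is the 3,6-cis (6R) arrangement of the target, while sulfoxide, methyl ester, diene and O–O bond tolerate mild acid at room temperature.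

Step 6
Reactants: 15 methyl 2-[(3R,6R)-6-methoxy-6-[(14E,16E)-octadeca-14,16-dienyl]-5-[(R)-p-tolylsulfinyl]-1,2-dioxan-3-yl]acetate
Product: 16 xestin A, methyl 2-[(3R,6R)-6-methoxy-6-[(14E,16E)-octadeca-14,16-dienyl]-3,6-dihydro-1,2-dioxin-3-yl]acetate
Conditions: toluene, NaHCO3 (solid), BHT (5 mol %), argon, 105 °C
Reagents that add atoms: none
Why: Thermal sulfoxide syn-elimination through a five-membered cyclic transition state can only take a hydrogen from C4 because C6 is quaternary, so it should give the ring C4=C5 bond and erase the C5 and sulfur stereocentres while C3 and C6 stay untouched.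

**Compound list**

1 | 1-bromo-6-chlorohexane | ClCCCCCCBr | starting material
2 | (2E,4E)-hexa-2,4-dienyl acetate (sorbyl acetate) | C/C=C/C=C/COC(C)=O | starting material
3 | 6-chlorohexylmagnesium bromide | ClCCCCCC[Mg]Br | intermediate
4 | (2E,4E)-12-chlorododeca-2,4-diene | C/C=C/C=C/CCCCCCCCl | intermediate
5 | ethyl 7-bromoheptanoate | CCOC(=O)CCCCCCBr | starting material
6 | (8E,10E)-dodeca-8,10-dienylmagnesium chloride | C/C=C/C=C/CCCCCCC[Mg]Cl | intermediate
7 | ethyl (15E,17E)-nonadeca-15,17-dienoate | C/C=C/C=C/CCCCCCCCCCCCCC(=O)OCC | intermediate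
8 | (R)-methyl p-tolyl sulfoxide | C[S@@](=O)c1ccc(C)cc1 | starting material
9 | [(R)-p-tolylsulfinyl]methyllithium | [Li]C[S@@](=O)c1ccc(C)cc1 | intermediate
10 | (16E,18E)-1-[(R)-p-tolylsulfinyl]icosa-16,18-dien-2-one | C/C=C/C=C/CCCCCCCCCCCCCC(=O)C[S@@](=O)c1ccc(C)cc1 | intermediate
11 | methyl but-3-enoate | C=CCC(=O)OC | starting material
12 | dioxygen | O=O | starting material
13 | methyl (3R,20E,22E)-3-hydroperoxy-6-oxo-5-[(R)-p-tolylsulfinyl]tetracosa-20,22-dienoate (C5 unassigned) | C/C=C/C=C/CCCCCCCCCCCCCC(=O)C(C[C@@H](CC(=O)OC)OO)[S@@](=O)c1ccc(C)cc1 | intermediate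
14 | methyl 2-[(3R)-6-hydroxy-6-[(14E,16E)-octadeca-14,16-dienyl]-5-[(R)-p-tolylsulfinyl]-1,2-dioxan-3-yl]acetate (C5, C6 unassigned) | C/C=C/C=C/CCCCCCCCCCCCCC1(O)OO[C@H](CC(=O)OC)CC1[S@@](=O)c1ccc(C)cc1 | intermediate
15 | methyl 2-[(3R,6R)-6-methoxy-6-[(14E,16E)-octadeca-14,16-dienyl]-5-[(R)-p-tolylsulfinyl]-1,2-dioxan-3-yl]acetate (C5 unassigned) | C/C=C/C=C/CCCCCCCCCCCCC[C@]1(OC)C([S@@](=O)c2ccc(C)cc2)C[C@@H](CC(=O)OC)OO1 | intermediate
16 | xestin A, methyl 2-[(3R,6R)-6-methoxy-6-[(14E,16E)-octadeca-14,16-dienyl]-3,6-dihydro-1,2-dioxin-3-yl]acetate | C/C=C/C=C/CCCCCCCCCCCCC[C@]1(OC)C=C[C@@H](CC(=O)OC)OO1 | target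

**Totals**

Total step count: 6. Longest linear sequence: 6 steps (1 and 2 to 16).

**Steps most likely to fail**

Step 4 (proposed new method). The C5 radical and the intermediate peroxyl radical may add to the conjugated tail diene or abstract allylic hydrogen, so that oligomeric peroxides form in place of the three-component adduct; slow enolisation of 10 may also let autoxidation of the alkene dominate. The fallback builds the ring by known ionic chemistry and sets out from 10. C-alkylation at C5 with methyl (E)-4-bromobut-2-enoate (K2CO3, acetone, 0–23 °C, product kept cold) should give methyl (2E,20E,22E)-6-oxo-5-[(R)-p-tolylsulfinyl]tetracosa-2,20,22-trienoate F1. Urea–hydrogen peroxide with Sc(OTf)3 (cat.) in MeOH should convert the ketone into the methoxy hydroperoxy ketal, methyl (2E,20E,22E)-6-hydroperoxy-6-methoxy-5-[(R)-p-tolylsulfinyl]tetracosa-2,20,22-trienoate F2. Et2NH in CF3CH2OH should then bring about the 6-exo intramolecular peroxy-Michael addition of the OOH group to C3 of the enoate. The methoxy dioxane forms as C3/C6 isomers; after equilibration at C6 under the step 5 conditions and chromatography the sequence comes back to the route at 15.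

Step 6. At the temperature that sulfenic acid extrusion requires, O–O homolysis or rearrangement of the allylic peroxy ketal and attack by sulfenic acid follow-up products may erode the dioxene. The fallback moves the elimination to a lower temperature and sets out from 14. Through its ring-opened tautomer 13 the hemiketal is an α-sulfinyl ketone, a class that loses sulfenic acid at 50–65 °C (benzene, NaHCO3). This should give methyl (3R,4E,20E,22E)-3-hydroperoxy-6-oxotetracosa-4,20,22-trienoate F3. Irradiation at 350 nm in dilute MeCN should isomerise the enone E to Z, and the Z isomer is drained from the photoequilibrium by closing to methyl 2-[(3R)-6-hydroxy-6-[(14E,16E)-octadeca-14,16-dienyl]-3,6-dihydro-1,2-dioxin-3-yl]acetate F4. Acid-catalysed exchange of this allylic hemiketal in MeOH, established for 3,6-dihydro-1,2-dioxin-3-ols, then leads to 16 with its C6 epimer removed by chromatography.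

Step 5. Ionisation at C6 may be sluggish beside the electron-poor C5, acid may open the ring and fragment the hydroperoxy ketone, and equilibration at C6 may stay incomplete. The fallback sets out from 14 and forms the O–CH3 bond instead of the C6–O bond: Purdie-type O-methylation of the hemiketal hydroxyl with MeI and Ag2O (CH2Cl2, dark, 23 °C) proceeds without ionisation and with retention of the axial hemiketal configuration, and comes back to the route at 15.

**Further compounds**

F1 | step 4 | methyl (2E,20E,22E)-6-oxo-5-[(R)-p-tolylsulfinyl]tetracosa-2,20,22-trienoate | C/C=C/C=C/CCCCCCCCCCCCCC(=O)C(C/C=C/C(=O)OC)[S@@](=O)c1ccc(C)cc1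
F2 | step 4 | methyl (2E,20E,22E)-6-hydroperoxy-6-methoxy-5-[(R)-p-tolylsulfinyl]tetracosa-2,20,22-trienoate | C/C=C/C=C/CCCCCCCCCCCCCC(OC)(OO)C(C/C=C/C(=O)OC)[S@@](=O)c1ccc(C)cc1
F3 | step 6 | methyl (3R,4E,20E,22E)-3-hydroperoxy-6-oxotetracosa-4,20,22-trienoate | C/C=C/C=C/CCCCCCCCCCCCCC(=O)/C=C/[C@@H](CC(=O)OC)OO
F4 | step 6 | methyl 2-[(3R)-6-hydroxy-6-[(14E,16E)-octadeca-14,16-dienyl]-3,6-dihydro-1,2-dioxin-3-yl]acetate | C/C=C/C=C/CCCCCCCCCCCCCC1(O)C=C[C@@H](CC(=O)OC)OO1
F0 | step 5 | none | none
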